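The vessel is a stirred flask of constant volume, and the quick number wanted is how much target each of two such flasks holds when it is stopped.

all flasks: free catalyst 0.30 mM
- north-east: starting material 0.0020 M (fed, over 4.0 s); impurity 0.18 mM; run made earlier
- south: starting material 0.0020 M (fed, over 4.0 s); impurity 0.63 mM; run made earlier
- autumn: starting material 0.0020 M; impurity 0.50 mM; everything together at the start; time 0.60 min
- summer: starting material 0.0020 M (fed, over 4.0 s); impurity 0.13 mM; time 2.5 min

- north-east (time / s: target / %, starting material / %): 10.0: 6, 88; 20.0: 11, 76; 40.0: 17, 69; 50.0: 17, 65; 80.0: 21, 59
- south (time / s: target / %, starting material / %): 15.0: 7, 80; 30.0: 13, 73; 50.0: 18, 65; 60.0: 18, 61; 80.0: 23, 58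

(readings scatter by 1.5 percentage points)



* which one finishes higher in amount of target, in percent of the starting material charged ("neither" within 2 percentage points) (autumn / summer / neither)
* amount of target at the end, in percent of the starting material charged, autumn
* amount of target at the end, in percent of the starting material charged, summer

The hunch that autumn's heavier impurity costs it target finds little in the earlier runs: the south run carries 3.50 times the impurity of the north-east run, yet at 80.0 s their target reads 23 % against 21 %, a gap of 2 percentage points beside a scatter of 1.5 points on each reading. My own reckoning uses the filling time, the relaxation time of a first-order rise to a plateau, read from the north-east target at 20.0 s and at twice that time, which gives 33.0 s and a plateau of 24.2 % of the charge. Autumn stops after 1.09 filling times and summer, which runs longer than autumn, after 4.55, so I reckon 16.1 % for autumn and 23.9 % for summer.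

The forecast, holding that “Impurity therefore seems to have little effect”, gives 16.5 % for autumn and 25.5 % for summer, a little above my two figures, and names summer as the higher.

The flasks give 14.9 % in autumn and 27.3 % in summer, so summer finishes higher, as forecast.

    starting material ⇌ isomer of the product (K = 0.290, k = 0.0130 s⁻¹)
    free catalyst → spent catalyst B (k = 0.0210 s⁻¹)
    free catalyst + impurity → spent catalyst A (k = 2400 L mol⁻¹ s⁻¹)
    starting material ⇌ target (K = 0.540, k = 0.00650 s⁻¹)

The time allowed is part of that difference: autumn given summer's time holds 27.3 % rather than 14.9 %, a gain of 12 points, and autumn left ten times its own time holds 29.4 %, a gain of 15 points, while autumn given summer's impurity stays at 14.9 %. The autumn flask read at 15 s has had 0.455 filling times, which reckons to 8.84 %, and its target stands at 7.87 %.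

The readings stem from a simulated flask from invented constants, and the scatter is random.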